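**Plan**

- Retrosynthesis: the three O–H groups are unmasked last (silyl ethers). The oxolane O1–C5 ether bond is then cut to a 1,4-diol, which is the reduced form of a 5-alkoxy-γ-butyrolactone. Finally the benzylic C–C4 bond and the C3–carbinol C bond are cut in one operation.
- Enabling feature: oxolane C4 (benzyl-bearing) and C3 (carbinol-bearing) lie between two CH2–O carbons. With C2 raised to a lactone C=O and C5 to an acetal, C4/C3 become the β/α carbons of a butenolide. The benzylic carbon is an aldehyde carbon in umpoled form (1,3-dithiane) and the carbinol carbon is an aldehyde C=O.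
- Forward: the vanillin-derived dithiane anion, (5R)-5-(l-menthyloxy)-2(5H)-furanone and silylated syringaldehyde are joined in one tandem conjugate addition/aldol. The chain is then silylated, desulfurized, reduced to the diol, re-closed to the oxolane and desilylated.
- Stereochemistry: the bought acetal stereocentre directs C4 (anti addition), C4 directs C3 (trans), and a titanium enolate sets the carbinol carbon (syn aldol), all in the key step. The acetal carbon afterwards becomes a CH2.

Key step: step 4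

Assumption: (5R)-5-(l-menthyloxy)-2(5H)-furanone is taken as a purchasable chiral building block. Lactone intermediates are numbered with C2 = C=O.

**Step 1**
Reactants: 1 vanillin
Product: 2 4-(1,3-dithian-2-yl)-2-methoxyphenol
Conditions: HS(CH2)3SH (1.1 equiv), BF3·OEt2 (cat.), CH2Cl2, 0 °C → rt
Reagents that add atoms: propane-1,3-dithiol, SCCCS
Why: Lewis-acid-catalysed dithioacetalization of an aryl aldehyde, which tolerates the free phenol and installs the umpolung handle at the future benzylic carbon.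

**Step 2**
Reactants: 2 4-(1,3-dithian-2-yl)-2-methoxyphenol
Product: 3 2-[3-methoxy-4-(triisopropylsilyloxy)phenyl]-1,3-dithiane
Conditions: TIPSCl, imidazole, DMF, rt
Reagents that add atoms: triisopropylsilyl chloride, CC(C)[Si](Cl)(C(C)C)C(C)C
Why: Standard phenol silylation; the bulky aryl TIPS ether should withstand n-BuLi at low temperature, Raney nickel and LiAlH4 and is removed by fluoride at the end.

**Step 3**
Reactants: 4 syringaldehyde
Product: 5 3,5-dimethoxy-4-(triisopropylsilyloxy)benzaldehyde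
Conditions: TIPSCl, imidazole, DMAP (cat.), DMF, rt → 40 °C
Reagents that add atoms: triisopropylsilyl chloride, CC(C)[Si](Cl)(C(C)C)C(C)C
Why: Phenol silylation of the di-ortho-substituted phenol (mild warming for the hindered oxygen) gives a non-enolizable aldehyde for the aldol.

**Step 4**
Reactants: 3 2-[3-methoxy-4-(triisopropylsilyloxy)phenyl]-1,3-dithiane; 6 (5R)-5-[(1R,2S,5R)-menthyloxy]-2(5H)-furanone; 5 3,5-dimethoxy-4-(triisopropylsilyloxy)benzaldehyde
Product: 10 (3S,4R,5R)-3-{(S)-hydroxy[3,5-dimethoxy-4-(triisopropylsilyloxy)phenyl]methyl}-4-{2-[3-methoxy-4-(triisopropylsilyloxy)phenyl]-1,3-dithian-2-yl}-5-[(1R,2S,5R)-menthyloxy]dihydrofuran-2(3H)-one, via 2-lithio-1,3-dithiane 7 (not isolated), via lithium lactone enolate 8 (not isolated), via triisopropoxytitanium enolate 9 (not isolated)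
Conditions: n-BuLi (1.0 equiv), THF, −78 → −20 °C; 6 (1.05 equiv), −78 °C; ClTi(Oi-Pr)3 (1.2 equiv), −78 → −40 °C; 5 (1.3 equiv), −78 °C; aq NH4Cl
Reagents that add atoms: none
Why: The lithiated dithiane carbon (acyl-anion equivalent of the vanillyl carbon) adds 1,4 to the butenolide β-carbon, and the lactone enolate, after Li→Ti exchange, is intercepted at Cα by the aldehyde, so the benzylic C–ring C bond and the ring C–carbinol C bond form in one flask. The closest known reaction type is the tandem conjugate addition/enolate trapping of 2-aryl-2-lithio-1,3-dithianes with 5-alkoxy-2(5H)-furanones, combined with the aldol addition of transmetalated titanium enolates. No ring is closed; the lactone-acetal ring of 6 is carried through as the latent oxolane. The new C4 centre is set by attack anti to the C5 menthyloxy group (the one bought stereocentre), and the new C3 centre by aldehyde approach anti to the bulky C4 dithianyl group (3,4-trans). The carbinol centre is set by the closed boat-like transition state that triisopropoxytitanium enolates of ring-locked E-enolates should adopt, which favours the syn (erythro) aldol, here the (S)-carbinol; a lithium enolate in a chair-like transition state would favour the anti epimer. The step needs 1,4- over 1,2-addition, secured by the soft sulfur- and aryl-stabilised anion, and no surviving dithiane anion when the aldehyde is added, secured by the slight excess of 6.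

**Step 5**
Reactants: 10 aldol adduct (name as above)
Product: 11 (3S,4R,5R)-3-{(S)-(tert-butyldimethylsilyloxy)[3,5-dimethoxy-4-(triisopropylsilyloxy)phenyl]methyl}-4-{2-[3-methoxy-4-(triisopropylsilyloxy)phenyl]-1,3-dithian-2-yl}-5-[(1R,2S,5R)-menthyloxy]dihydrofuran-2(3H)-one
Conditions: TBSOTf, 2,6-lutidine, CH2Cl2, −40 → 0 °C
Reagents that add atoms: tert-butyldimethylsilyl triflate, CC(C)(C)[Si](C)(C)OS(=O)(=O)C(F)(F)F
Why: Silyl triflate silylation of a hindered secondary alcohol under non-nucleophilic base blocks retro-aldol cleavage and keeps the benzylic oxygen from taking part in the later ring closure.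

**Step 6**
Reactants: 11 silylated aldol adduct (name as above)
Product: 12 (3S,4R,5R)-3-{(S)-(tert-butyldimethylsilyloxy)[3,5-dimethoxy-4-(triisopropylsilyloxy)phenyl]methyl}-4-[3-methoxy-4-(triisopropylsilyloxy)benzyl]-5-[(1R,2S,5R)-menthyloxy]dihydrofuran-2(3H)-one
Conditions: Raney Ni (W-2, washed neutral, excess), EtOH–THF, rt
Reagents that add atoms: none
Why: Raney nickel desulfurization cleaves the two benzylic C–S bonds of the 2-aryl-1,3-dithiane to ArCH2, and the neutral catalyst at room temperature should spare the silyl ethers and the lactone acetal.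

**Step 7**
Reactants: 12 benzyl lactone acetal (name as above)
Product: 13 (2R,3R)-2-{(S)-(tert-butyldimethylsilyloxy)[3,5-dimethoxy-4-(triisopropylsilyloxy)phenyl]methyl}-3-[3-methoxy-4-(triisopropylsilyloxy)benzyl]butane-1,4-diol
Conditions: LiAlH4, THF, 0 °C; aq Rochelle salt
Reagents that add atoms: none
Why: Hydride reduction of the γ-alkoxy lactone reduces the C=O to CH2OH, and the released hemiacetal collapses to an aldehyde that is reduced to the second CH2OH with loss of menthol, so the auxiliary is removed without touching the three stereocentres.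

**Step 8**
Reactants: 13 1,4-diol (name as above)
Product: 15 (3R,4R)-3-{(S)-(tert-butyldimethylsilyloxy)[3,5-dimethoxy-4-(triisopropylsilyloxy)phenyl]methyl}-4-[3-methoxy-4-(triisopropylsilyloxy)benzyl]oxolane, via primary monotosylate 14 (not isolated)
Conditions: TsCl (1.1 equiv), pyridine, DMAP (cat.), CH2Cl2, 0 °C → rt, then 50 °C
Reagents that add atoms: none
Why: Mono-sulfonylation of the less hindered primary hydroxyl is followed by 5-exo-tet intramolecular Williamson etherification by the other primary hydroxyl (the regioisomeric monotosylate converges on the same ring), and the silylated benzylic oxygen cannot compete.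

**Step 9**
Reactants: 15 protected oxolane (name as above)
Product: 16 4-[(S)-hydroxy{(3R,4R)-4-[(4-hydroxy-3-methoxyphenyl)methyl]oxolan-3-yl}methyl]-2,6-dimethoxyphenol
Conditions: TBAF (3.5 equiv), AcOH (3.5 equiv), THF, 0 °C → rt
Reagents that add atoms: none
Why: Fluoride-mediated global desilylation removes both aryl TIPS ethers and the benzylic TBS ether, with acetic acid buffering to suppress phenoxide-driven quinone methide formation at the carbinol carbon.

**Compound list**

1 | vanillin | COc1cc(C=O)ccc1O | starting material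
2 | 4-(1,3-dithian-2-yl)-2-methoxyphenol | COc1cc(C2SCCCS2)ccc1O | intermediate
3 | 2-[3-methoxy-4-(triisopropylsilyloxy)phenyl]-1,3-dithiane | COc1cc(C2SCCCS2)ccc1O[Si](C(C)C)(C(C)C)C(C)C | intermediate
4 | syringaldehyde | COc1cc(C=O)cc(OC)c1O | starting material
5 | 3,5-dimethoxy-4-(triisopropylsilyloxy)benzaldehyde | COc1cc(C=O)cc(OC)c1O[Si](C(C)C)(C(C)C)C(C)C | intermediate
6 | (5R)-5-[(1R,2S,5R)-menthyloxy]-2(5H)-furanone | O=C1C=C[C@H](O[C@@H]2C[C@H](C)CC[C@H]2C(C)C)O1 | starting material
7 | 2-lithio-2-[3-methoxy-4-(triisopropylsilyloxy)phenyl]-1,3-dithiane (not isolated) | COc1cc(C2([Li])SCCCS2)ccc1O[Si](C(C)C)(C(C)C)C(C)C | intermediate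
8 | lithium enolate of the (4R,5R)-conjugate adduct (not isolated) | COc1cc(C2(SCCCS2)[C@H]3[C@H](O[C@@H]4C[C@H](C)CC[C@H]4C(C)C)OC(O[Li])=C3)ccc1O[Si](C(C)C)(C(C)C)C(C)C | intermediate
9 | triisopropoxytitanium enolate of the (4R,5R)-conjugate adduct (not isolated) | COc1cc(C2(SCCCS2)[C@H]3[C@H](O[C@@H]4C[C@H](C)CC[C@H]4C(C)C)OC(O[Ti](OC(C)C)(OC(C)C)OC(C)C)=C3)ccc1O[Si](C(C)C)(C(C)C)C(C)C | intermediate
10 | (3S,4R,5R)-3-[(S)-hydroxy(aryl)methyl]-4-(2-aryl-1,3-dithian-2-yl)-5-menthyloxy lactone (aldol adduct, full name in step 4) | COc1cc(C2(SCCCS2)[C@H]3[C@H](O[C@@H]4C[C@H](C)CC[C@H]4C(C)C)OC(=O)[C@@H]3[C@H](O)c2cc(OC)c(O[Si](C(C)C)(C(C)C)C(C)C)c(OC)c2)ccc1O[Si](C(C)C)(C(C)C)C(C)C | intermediate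
11 | TBS ether of 10 (full name in step 5) | COc1cc(C2(SCCCS2)[C@H]3[C@H](O[C@@H]4C[C@H](C)CC[C@H]4C(C)C)OC(=O)[C@@H]3[C@H](O[Si](C)(C)C(C)(C)C)c2cc(OC)c(O[Si](C(C)C)(C(C)C)C(C)C)c(OC)c2)ccc1O[Si](C(C)C)(C(C)C)C(C)C | intermediate
12 | desulfurized benzyl lactone acetal (full name in step 6) | COc1cc(C[C@H]2[C@H](O[C@@H]3C[C@H](C)CC[C@H]3C(C)C)OC(=O)[C@@H]2[C@H](O[Si](C)(C)C(C)(C)C)c2cc(OC)c(O[Si](C(C)C)(C(C)C)C(C)C)c(OC)c2)ccc1O[Si](C(C)C)(C(C)C)C(C)C | intermediate
13 | (2R,3R)-1,4-diol (full name in step 7) | COc1cc(C[C@@H](CO)[C@H](CO)[C@H](O[Si](C)(C)C(C)(C)C)c2cc(OC)c(O[Si](C(C)C)(C(C)C)C(C)C)c(OC)c2)ccc1O[Si](C(C)C)(C(C)C)C(C)C | intermediate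
14 | (2R,3R)-3-{(S)-(tert-butyldimethylsilyloxy)[3,5-dimethoxy-4-(triisopropylsilyloxy)phenyl]methyl}-4-hydroxy-2-[3-methoxy-4-(triisopropylsilyloxy)benzyl]butyl 4-methylbenzenesulfonate (not isolated) | COc1cc(C[C@@H](COS(=O)(=O)c3ccc(C)cc3)[C@H](CO)[C@H](O[Si](C)(C)C(C)(C)C)c2cc(OC)c(O[Si](C(C)C)(C(C)C)C(C)C)c(OC)c2)ccc1O[Si](C(C)C)(C(C)C)C(C)C | intermediate
15 | protected (3R,4R)-oxolane (full name in step 8) | COc1cc(C[C@H]2COC[C@@H]2[C@H](O[Si](C)(C)C(C)(C)C)c2cc(OC)c(O[Si](C(C)C)(C(C)C)C(C)C)c(OC)c2)ccc1O[Si](C(C)C)(C(C)C)C(C)C | intermediate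
16 | 4-[(S)-hydroxy{(3R,4R)-4-[(4-hydroxy-3-methoxyphenyl)methyl]oxolan-3-yl}methyl]-2,6-dimethoxyphenol | COc1cc(C[C@H]2COC[C@@H]2[C@H](O)c2cc(OC)c(O)c(OC)c2)ccc1O | target

**Step count and risks**

Total steps: 9. Longest linear sequence: 8 (steps 1, 2, 4, 5, 6, 7, 8, 9); step 3 is the side branch.

Steps most likely to fail:

1. Step 4. Simple diastereoselection at the carbinol carbon may be poor if the titanium exchange is incomplete or the closed transition state is chair-like, which would deliver the anti aldol. Fallback: set out from 8, omit the titanium exchange and add 5 directly at −78 °C. This should give 10 mixed with its carbinol epimer, (3S,4R,5R)-3-{(R)-hydroxy[3,5-dimethoxy-4-(triisopropylsilyloxy)phenyl]methyl}-4-{2-[3-methoxy-4-(triisopropylsilyloxy)phenyl]-1,3-dithian-2-yl}-5-menthyloxydihydrofuran-2(3H)-one F1. The mixture is oxidized under Parikh–Doering conditions (SO3·pyridine, DMSO, i-Pr2NEt, CH2Cl2, 0 °C; chosen because it spares the dithiane) to the single ketone (3S,4R,5R)-3-[3,5-dimethoxy-4-(triisopropylsilyloxy)benzoyl]-4-{2-[3-methoxy-4-(triisopropylsilyloxy)phenyl]-1,3-dithian-2-yl}-5-menthyloxydihydrofuran-2(3H)-one F2, whose epimerizable C3 should settle trans to C4. Chelation-controlled reduction with Zn(BH4)2 (Et2O, −30 °C), with zinc bridging the lactone and ketone carbonyls and hydride arriving from the face opposite ring C4, should give the syn alcohol. The route is rejoined at 10.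

2. Step 6. On the nickel surface the benzylic C–O bond next to the electron-rich ring may be hydrogenolysed, or the silyloxy group may be lost by base-promoted β-elimination. Fallback: remove sulfur before the carbinol exists. Set out from 8 and quench with aq NH4Cl to give (4R,5R)-4-{2-[3-methoxy-4-(triisopropylsilyloxy)phenyl]-1,3-dithian-2-yl}-5-menthyloxydihydrofuran-2(3H)-one F3. Raney nickel (EtOH, rt) then gives (4R,5R)-4-[3-methoxy-4-(triisopropylsilyloxy)benzyl]-5-menthyloxydihydrofuran-2(3H)-one F4. Its potassium enolate (KHMDS, THF, −78 °C) is treated with 5; attack anti to the C4 benzyl group and the open transition state expected for a potassium enolate should give the erythro (syn) aldol (3S,4R,5R)-3-{(S)-hydroxy[3,5-dimethoxy-4-(triisopropylsilyloxy)phenyl]methyl}-4-[3-methoxy-4-(triisopropylsilyloxy)benzyl]-5-menthyloxydihydrofuran-2(3H)-one F5. Silylation (TBSOTf, 2,6-lutidine) rejoins the route at 12.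

3. Step 8. Mono-activation of the diol may be unselective (bis-sulfonylation), or the alkoxide chemistry of steps 7–8 may cause 1,3-migration of the silyl group from the benzylic oxygen, after which the benzylic oxygen would close the wrong (2-aryl) oxolane. Fallback: never open the ring. Set out from 12 and reduce with DIBAL-H (1.1 equiv, toluene, −78 °C) to the lactol (3S,4R,5R)-3-{(S)-(tert-butyldimethylsilyloxy)[3,5-dimethoxy-4-(triisopropylsilyloxy)phenyl]methyl}-4-[3-methoxy-4-(triisopropylsilyloxy)benzyl]-5-menthyloxyoxolan-2-ol F6 (anomeric mixture). Ionic hydrogenation (Et3SiH, BF3·OEt2, CH2Cl2, −78 → −30 °C) should reduce both anomeric carbons through ring oxocarbenium ions, first at the lactol carbon and then at the menthyl acetal carbon with exocyclic loss of menthol. The low temperature is meant to keep the benzylic silyl ether from ionizing. The route is rejoined at 15.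

**Further compounds**

F1 | step 4 | (3S,4R,5R)-3-{(R)-hydroxy[3,5-dimethoxy-4-(triisopropylsilyloxy)phenyl]methyl}-4-{2-[3-methoxy-4-(triisopropylsilyloxy)phenyl]-1,3-dithian-2-yl}-5-menthyloxydihydrofuran-2(3H)-one | COc1cc(C2(SCCCS2)[C@H]3[C@H](O[C@@H]4C[C@H](C)CC[C@H]4C(C)C)OC(=O)[C@@H]3[C@@H](O)c2cc(OC)c(O[Si](C(C)C)(C(C)C)C(C)C)c(OC)c2)ccc1O[Si](C(C)C)(C(C)C)C(C)C
F2 | step 4 | (3S,4R,5R)-3-[3,5-dimethoxy-4-(triisopropylsilyloxy)benzoyl]-4-{2-[3-methoxy-4-(triisopropylsilyloxy)phenyl]-1,3-dithian-2-yl}-5-menthyloxydihydrofuran-2(3H)-one | COc1cc(C2(SCCCS2)[C@H]3[C@H](O[C@@H]4C[C@H](C)CC[C@H]4C(C)C)OC(=O)[C@@H]3C(=O)c2cc(OC)c(O[Si](C(C)C)(C(C)C)C(C)C)c(OC)c2)ccc1O[Si](C(C)C)(C(C)C)C(C)C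
F3 | step 6 | (4R,5R)-4-{2-[3-methoxy-4-(triisopropylsilyloxy)phenyl]-1,3-dithian-2-yl}-5-menthyloxydihydrofuran-2(3H)-one | COc1cc(C2(SCCCS2)[C@H]3[C@H](O[C@@H]4C[C@H](C)CC[C@H]4C(C)C)OC(=O)C3)ccc1O[Si](C(C)C)(C(C)C)C(C)C
F4 | step 6 | (4R,5R)-4-[3-methoxy-4-(triisopropylsilyloxy)benzyl]-5-menthyloxydihydrofuran-2(3H)-one | COc1cc(C[C@H]2[C@H](O[C@@H]3C[C@H](C)CC[C@H]3C(C)C)OC(=O)C2)ccc1O[Si](C(C)C)(C(C)C)C(C)C
F5 | step 6 | (3S,4R,5R)-3-{(S)-hydroxy[3,5-dimethoxy-4-(triisopropylsilyloxy)phenyl]methyl}-4-[3-methoxy-4-(triisopropylsilyloxy)benzyl]-5-menthyloxydihydrofuran-2(3H)-one | COc1cc(C[C@H]2[C@H](O[C@@H]3C[C@H](C)CC[C@H]3C(C)C)OC(=O)[C@@H]2[C@H](O)c2cc(OC)c(O[Si](C(C)C)(C(C)C)C(C)C)c(OC)c2)ccc1O[Si](C(C)C)(C(C)C)C(C)C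
F6 | step 8 | (3S,4R,5R)-3-{(S)-(tert-butyldimethylsilyloxy)[3,5-dimethoxy-4-(triisopropylsilyloxy)phenyl]methyl}-4-[3-methoxy-4-(triisopropylsilyloxy)benzyl]-5-menthyloxyoxolan-2-ol | COc1cc(C[C@H]2[C@H](O[C@@H]3C[C@H](C)CC[C@H]3C(C)C)OC(O)[C@@H]2[C@H](O[Si](C)(C)C(C)(C)C)c2cc(OC)c(O[Si](C(C)C)(C(C)C)C(C)C)c(OC)c2)ccc1O[Si](C(C)C)(C(C)C)C(C)C
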